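**Plan**

Locants (2,3-seco-labdane type): ring B is the cyclohexane C5–C6–C7–C8–C9–C10, ring C the pyran O–C8–C9–C11–C12–C13; C4 is the ester-bearing carbon on C5, C1/C2 the CH2CO2H arm on C10.
Retrosynthesis: remove one CH3 from C4 (enolate methylation), then cut C5–C10 and C8–C9 together, which opens both rings to the acyclic enol ether 11; cut its C8–O bond to alcohol 4 and keto-enoate 7.
Alcohol 4 (C9–C16, C20, C1, C2) comes from (R)-linalool by allylic oxidation and one-carbon carbonylation; 7 (C3–C8, C17) comes from hex-5-en-2-one.
Forward: one hydrogen-atom-transfer radical cascade closes ring C (C8–C9) and then ring B (C5–C10) in the same flask.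
Feature used: C8 is a fully substituted ether carbon (α-oxy radical), C10 the quaternary carbon two bonds away (tertiary radical once C8 has added to the C9=C10 olefin), and C5 carries the α-carbon of an ester (radical acceptor), so the three sites line up with matched polarity.
Stereochemistry: C13 from (R)-linalool; C8, C9, C10 and C5 from the two chair-like 6-exo closures, relayed from C13.

Key step: step 9

Remark: (R)-(−)-linalool of high enantiomeric purity is taken as the commercial source of C13; enol ethers 9 and 11 are drawn as the 1-ene isomers, the 2-ene isomers that may accompany them being equivalent in steps 7 and 9.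

**Route**

Step 1
Reactants: 1 (R)-linalool, (3R)-3,7-dimethylocta-1,6-dien-3-ol
Product: 2 (2E,6R)-2,6-dimethylocta-2,7-diene-1,6-diol
Conditions: SeO2 (cat.), t-BuOOH, CH2Cl2, rt
Reagents that add atoms: selenium dioxide O=[Se]=O (catalytic oxygen carrier); tert-butyl hydroperoxide CC(C)(C)OO
Why: SeO2/t-BuOOH allylic oxidation (ene reaction, then [2,3]-shift) should hydroxylate only the (E)-methyl group of the trisubstituted olefin, leaving the vinyl group and the stereocentre taken from 1 untouched.

Step 2
Reactants: 2 (2E,6R)-2,6-dimethylocta-2,7-diene-1,6-diol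
Product: 3 (2E,6R)-6-hydroxy-2,6-dimethylocta-2,7-dien-1-yl methyl carbonate
Conditions: ClCO2CH3, pyridine, CH2Cl2, 0 °C
Reagents that add atoms: methyl chloroformate COC(=O)Cl
Why: carbonate formation (O-acylation) should be selective for the primary allylic hydroxyl over the hindered tertiary one.

Step 3
Reactants: 3 (2E,6R)-6-hydroxy-2,6-dimethylocta-2,7-dien-1-yl methyl carbonate
Product: 4 methyl (3E,7R)-7-hydroxy-3,7-dimethylnona-3,8-dienoate
Conditions: Pd(OAc)2 (cat.), PPh3, CO (20 atm), THF, 50 °C
Reagents that add atoms: carbon monoxide [C-]#[O+]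
Why: decarboxylative carbonylation of an allylic carbonate, in which zerovalent palladium forms the π-allyl complex, CO inserts at the unsubstituted terminus and the released methoxide gives the β,γ-unsaturated methyl ester with the E geometry kept, the free tertiary allylic alcohol not being ionised.

Step 4
Reactants: 5 hex-5-en-2-one
Product: 6 4-oxopentanal
Conditions: O3, CH2Cl2, −78 °C; then (CH3)2S
Reagents that add atoms: ozone [O-][O+]=O
Why: ozonolysis with reductive work-up should cleave the terminal olefin to the aldehyde without touching the ketone.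

Step 5
Reactants: 6 4-oxopentanal
Product: 7 methyl (2E)-2-methyl-6-oxohept-2-enoate
Conditions: Ph3P=C(CH3)CO2CH3, CH2Cl2, rt
Reagents that add atoms: methyl 2-(triphenyl-λ5-phosphanylidene)propanoate COC(=O)C(C)=P(c1ccccc1)(c1ccccc1)c1ccccc1
Why: Wittig olefination with a stabilised ylide should take the aldehyde in preference to the methyl ketone and give the E enoate.

Step 6
Reactants: 7 methyl (2E)-2-methyl-6-oxohept-2-enoate
Product: 9 methyl (2E)-6-methoxy-2-methylhepta-2,6-dienoate, via dimethyl ketal 8 (not isolated)
Conditions: HC(OCH3)3, CH3OH, TsOH (cat.), rt; concentrate; TMSOTf, i-Pr2NEt, CH2Cl2, −20 °C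
Reagents that add atoms: trimethyl orthoformate COC(OC)OC
Why: ketalisation followed by silyl triflate/amine elimination of methanol (ketal to enol ether) should give the 2-methoxyalkene, no stereocentre being involved.

Step 7
Reactants: 4 methyl (3E,7R)-7-hydroxy-3,7-dimethylnona-3,8-dienoate; 9 methyl (2E)-6-methoxy-2-methylhepta-2,6-dienoate
Product: 10 methyl (2E)-6-methoxy-6-{[(3R,6E)-9-methoxy-3,7-dimethyl-9-oxonona-1,6-dien-3-yl]oxy}-2-methylhept-2-enoate (both epimers at the ketal carbon C8)
Conditions: PPTS (cat.), CH2Cl2, 0 °C
Reagents that add atoms: none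
Why: acid-catalysed Markovnikov addition of an alcohol to a 2-alkoxyalkene (the reaction that makes 2-methoxyprop-2-yl ethers) tolerates tertiary alcohols and forms the C8–O bond, the new ketal centre being erased in step 8.

Step 8
Reactants: 10 methyl (2E)-6-methoxy-6-{[(3R,6E)-9-methoxy-3,7-dimethyl-9-oxonona-1,6-dien-3-yl]oxy}-2-methylhept-2-enoate
Product: 11 methyl (2E)-6-{[(3R,6E)-9-methoxy-3,7-dimethyl-9-oxonona-1,6-dien-3-yl]oxy}-2-methylhepta-2,6-dienoate
Conditions: TMSOTf, i-Pr2NEt, CH2Cl2, −78 to −30 °C
Reagents that add atoms: none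
Why: ketal-to-enol-ether elimination, in which the silyl triflate should take the less hindered methoxy group and the amine remove a proton from the oxocarbenium ion, the cold keeping the resulting allyl vinyl ether from Claisen rearrangement.

Step 9
Reactants: 11 methyl (2E)-6-{[(3R,6E)-9-methoxy-3,7-dimethyl-9-oxonona-1,6-dien-3-yl]oxy}-2-methylhepta-2,6-dienoate
Product: 12 methyl 2-[(2R,4aS,5R,6R,8aS)-2-ethenyl-5-(2-methoxy-2-oxoethyl)-2,5,8a-trimethyl-octahydro-2H-chromen-6-yl]propanoate (both epimers at the propanoate α-carbon C4)
Conditions: Fe(acac)3 (0.3 equiv), PhSiH3, EtOH/(CH2OH)2, 0.01 M, rt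
Reagents that add atoms: none
Why: Proposed new method: the iron hydride generated from Fe(acac)3 and PhSiH3 should deliver a hydrogen atom to the terminal CH2 of the 2-alkoxyalkene (the most electron-rich and least hindered of the four olefins), giving the tertiary α-oxy radical at C8, which closes ring C by 6-exo-trig addition to C9; the tertiary C10 radical so formed closes ring B by 6-exo-trig addition to C5 of the enoate, and the ester-stabilised C4 radical is reduced and protonated by the medium. The closest known reactions are iron-mediated hydrogen-atom-transfer couplings of enol ethers with enoates (Giese type) and hydrogen-atom-transfer-initiated radical bicyclisations of polyenes, and the polarity is matched at every stage (nucleophilic radical on a neutral, then on an electron-poor olefin). C9 follows from the chair-like transition state of the first closure with the C9=C10 olefin equatorial, and C8 from the fact that any such chair puts one C8 group 1,3-syn to one C13 group, the cheapest pair being the new CH3 on C8 against the flat vinyl on C13, which at the same time lets the C13 centre taken from linalool choose the olefin face. C10 is set in the second chair, where one of its groups must again sit 1,3-syn to the axial C8 methyl and CH3 is preferred over the CH2CO2CH3 arm, and C5 by the equatorial position of the acceptor carbon C4; C7 and C10 being both equatorial on ring C, the B/C fusion is trans. The step needs the first 6-exo closure to outrun reduction, 1,5-hydrogen shift from C11 and C–O β-scission of the C8 radical (high dilution, slow hydride turnover, room temperature), and it needs the size difference CH3 < CH2R at C8 and C10 to be expressed, which the fully substituted neighbours C13 and C8 should enforce.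

Step 10
Reactants: 12 methyl 2-[(2R,4aS,5R,6R,8aS)-2-ethenyl-5-(2-methoxy-2-oxoethyl)-2,5,8a-trimethyl-octahydro-2H-chromen-6-yl]propanoate
Product: 13 2-[(2R,4aS,5R,6R,8aS)-2-ethenyl-6-(1-methoxy-1-oxopropan-2-yl)-2,5,8a-trimethyl-octahydro-2H-chromen-5-yl]acetic acid (both epimers at C4)
Conditions: LiOH, THF/H2O, 0 °C to rt; then aq. HCl
Reagents that add atoms: lithium hydroxide [Li+].[OH-]
Why: saponification should be faster at the unbranched CH2CO2CH3 ester than at the α-branched ester held against the ring, and no stereocentre that matters is touched.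

Step 11
Reactants: 13 2-[(2R,4aS,5R,6R,8aS)-2-ethenyl-6-(1-methoxy-1-oxopropan-2-yl)-2,5,8a-trimethyl-octahydro-2H-chromen-5-yl]acetic acid
Product: 14 2-[(2R,4aS,5R,6S,8aS)-2-ethenyl-6-(1-methoxy-2-methyl-1-oxopropan-2-yl)-2,5,8a-trimethyl-octahydro-2H-chromen-5-yl]acetic acid (CNP0280657.1)
Conditions: LiN(i-Pr)2 (2.5 equiv), THF/DMPU, −78 to −40 °C; CH3I; aq. NH4Cl
Reagents that add atoms: iodomethane CI
Why: ester enolate alkylation, in which the carboxylate formed by the first equivalent of base shields C1, the second equivalent enolises only the ester, and C-methylation makes C4 a quaternary, non-stereogenic carbon (the descriptor at C5 changes from R to S only through the priority rules).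

**Compound list**

1 | (R)-linalool, (3R)-3,7-dimethylocta-1,6-dien-3-ol | C=C[C@](C)(O)CCC=C(C)C | starting material
2 | (2E,6R)-2,6-dimethylocta-2,7-diene-1,6-diol | C=C[C@](C)(O)CC/C=C(\C)CO | intermediate
3 | (2E,6R)-6-hydroxy-2,6-dimethylocta-2,7-dien-1-yl methyl carbonate | C=C[C@](C)(O)CC/C=C(\C)COC(=O)OC | intermediate
4 | methyl (3E,7R)-7-hydroxy-3,7-dimethylnona-3,8-dienoate | C=C[C@](C)(O)CC/C=C(\C)CC(=O)OC | intermediate
5 | hex-5-en-2-one | CC(=O)CCC=C | starting material
6 | 4-oxopentanal | CC(=O)CCC=O | intermediate
7 | methyl (2E)-2-methyl-6-oxohept-2-enoate | CC(=O)CC/C=C(\C)C(=O)OC | intermediate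
8 | methyl (2E)-6,6-dimethoxy-2-methylhept-2-enoate | CC(OC)(OC)CC/C=C(\C)C(=O)OC | intermediate (not isolated)
9 | methyl (2E)-6-methoxy-2-methylhepta-2,6-dienoate | C=C(OC)CC/C=C(\C)C(=O)OC | intermediate
10 | methyl (2E)-6-methoxy-6-{[(3R,6E)-9-methoxy-3,7-dimethyl-9-oxonona-1,6-dien-3-yl]oxy}-2-methylhept-2-enoate, both epimers at the ketal carbon | C=C[C@](C)(OC(C)(OC)CC/C=C(\C)C(=O)OC)CC/C=C(\C)CC(=O)OC | intermediate
11 | methyl (2E)-6-{[(3R,6E)-9-methoxy-3,7-dimethyl-9-oxonona-1,6-dien-3-yl]oxy}-2-methylhepta-2,6-dienoate | C=C[C@](C)(OC(=C)CC/C=C(\C)C(=O)OC)CC/C=C(\C)CC(=O)OC | intermediate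
12 | methyl 2-[(2R,4aS,5R,6R,8aS)-2-ethenyl-5-(2-methoxy-2-oxoethyl)-2,5,8a-trimethyl-octahydro-2H-chromen-6-yl]propanoate, both epimers at the propanoate α-carbon | C=C[C@@]1(C)CC[C@H]2[C@](C)(CC(=O)OC)[C@@H](C(C)C(=O)OC)CC[C@]2(C)O1 | intermediate
13 | 2-[(2R,4aS,5R,6R,8aS)-2-ethenyl-6-(1-methoxy-1-oxopropan-2-yl)-2,5,8a-trimethyl-octahydro-2H-chromen-5-yl]acetic acid, both epimers at the propanoate α-carbon | C=C[C@@]1(C)CC[C@H]2[C@](C)(CC(=O)O)[C@@H](C(C)C(=O)OC)CC[C@]2(C)O1 | intermediate
14 | 2-[(2R,4aS,5R,6S,8aS)-2-ethenyl-6-(1-methoxy-2-methyl-1-oxopropan-2-yl)-2,5,8a-trimethyl-octahydro-2H-chromen-5-yl]acetic acid | C=C[C@@]1(C)CC[C@H]2[C@](C)(CC(=O)O)[C@@H](C(C)(C)C(=O)OC)CC[C@]2(C)O1 | target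

**Summary**

Total step count: 11.
Longest linear sequence: 8 steps (1 → 2 → 3 → 4 → 10 → 11 → 12 → 13 → 14; steps 1, 2, 3, 7, 8, 9, 10, 11).

**Steps most likely to fail**

Step 9 (Proposed new method). The C8 radical may be reduced before it cyclises, may take the allylic hydrogen at C11 by a 1,5-shift, or may fragment at the C13–O bond; the chair preferences at C8 and C10 may also be expressed only weakly. The fallback closes the two rings in separate, established operations and sets out from 11. A catalytic Lewis acid (In(OTf)3, CH2Cl2, −78 °C) should turn the enol ether into the oxocarbenium ion, which closes ring C in a Prins-type oxonium-ene reaction (chair, hydrogen lost from the C10 methyl) to give methyl (2E)-5-[(2S,3S,6R)-6-ethenyl-3-(4-methoxy-4-oxobut-1-en-2-yl)-2,6-dimethyloxan-2-yl]-2-methylpent-2-enoate F1. Iron-mediated reductive olefin–enoate coupling of F1 (Fe(acac)3, PhSiH3, EtOH, 60 °C; hydrogen atom to the new 1,1-disubstituted olefin, 6-exo Giese closure of the C10 radical) should then give 12, where the route is rejoined.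

Step 8. The silyl triflate may ionise the tertiary allylic C13–O bond instead of removing methanol, and the allyl vinyl ether may rearrange ([3,3]) on warming. The fallback avoids the enol ether and sets out from 10. Exchange of the methoxy group with PhSeSiMe3 and catalytic TMSOTf at −78 °C should give the O,Se-ketal methyl (2E)-6-{[(3R,6E)-9-methoxy-3,7-dimethyl-9-oxonona-1,6-dien-3-yl]oxy}-2-methyl-6-(phenylselanyl)hept-2-enoate F2. Selenium abstraction with (Me3Si)3SiH and Et3B/air at −20 °C under high dilution generates the same C8 radical by a silane chain, and the two 6-exo closures should lead to 12, where the route is rejoined.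

Step 7. The hindered tertiary allylic alcohol may add too slowly, so that acid-promoted loss of water from 4 or self-condensation of 9 takes over. The fallback forms the ketal under aprotic conditions and sets out from 4. Silylation (Me3SiCl, imidazole, DMF) gives methyl (3E,7R)-3,7-dimethyl-7-[(trimethylsilyl)oxy]nona-3,8-dienoate F3. Ketal formation of F3 with ketone 7 and CH3OSiMe3 under catalytic TMSOTf (CH2Cl2, −78 °C; silyl ether plus ketone to ketal) should give 10, where the route is rejoined.

Further compounds
F1 | step 9 | methyl (2E)-5-[(2S,3S,6R)-6-ethenyl-3-(4-methoxy-4-oxobut-1-en-2-yl)-2,6-dimethyloxan-2-yl]-2-methylpent-2-enoate | C=C[C@@]1(C)CC[C@@H](C(=C)CC(=O)OC)[C@](C)(CC/C=C(\C)C(=O)OC)O1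
F2 | step 8 | methyl (2E)-6-{[(3R,6E)-9-methoxy-3,7-dimethyl-9-oxonona-1,6-dien-3-yl]oxy}-2-methyl-6-(phenylselanyl)hept-2-enoate | C=C[C@](C)(OC(C)([Se]c1ccccc1)CC/C=C(\C)C(=O)OC)CC/C=C(\C)CC(=O)OC
F3 | step 7 | methyl (3E,7R)-3,7-dimethyl-7-[(trimethylsilyl)oxy]nona-3,8-dienoate | C=C[C@](C)(O[Si](C)(C)C)CC/C=C(\C)CC(=O)OC
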